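## Structural features

The target (11) is a flavonol: a 4H-chromen-4-one in which benzene ring A (C4a, C5–C8, C8a) is fused to γ-pyranone ring C (O1, C2, C3, C4), with a 4-methoxyphenyl ring B joined to C2 by a single C–C bond. Ring C carries a free hydroxyl at C3. Ring A carries a free hydroxyl at C5, hydrogen-bonded to the C4 carbonyl, and a 3-methylbut-2-enyl (prenyl) ether at C7; C6 and C8 are unsubstituted. There is no stereocenter, so no stereocenters stand next to each other, and the prenyl alkene ends in two identical methyl groups and has no geometry to control. The fragile groups are the prenyl aryl ether (ionizes under protic or Lewis acid, undergoes aromatic Claisen rearrangement on strong heating), the 3-hydroxy-4-pyranone enol (oxidized in aerated base) and the aryl methyl ether, which forbids any global dealkylation. The real difficulty is not the skeleton but telling four oxygens apart (3-OH, 5-OH, 7-O-prenyl, 4'-OMe) while building ring C with oxygen already at C3. The key step exploits the 1,3,5-oxygenation of ring A at C5, C7 and C8a: this ring is phloroglucinol, whose three C–H carbons (future C4a, C6, C8) and three hydroxyls (future O1, 5-OH, 7-OH) are interchangeable by threefold symmetry. C4–C4a and O1–C2 can therefore be made on the unprotected triol with no regiochemical question.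

## Logic of the disconnections

11 ⇒ 10. The O3–H of 11 is traced back to an O3–C(acyl) bond, a pivaloyl ester. The reason is that O3 is the second most acidic oxygen of the flavonol and would compete in the etherification at O7. The gain is that the acyl group is not installed in a separate step, because it arrives with the ring C precursor. The demand on the forward step is cleavage of a hindered ester by a reagent that leaves the allylic ether, the methyl ether and the pyranone alone.

10 ⇒ 8 + 9. The O7–CH2 bond of the prenyl ether is cut. An allyl aryl ether would not survive the temperature of the ring-forming step, so it has to be attached afterwards. The gain is a ring A with two free hydroxyls that stem from equivalent positions of a symmetric arene. The demand is alkylation at O7 only: not at O5, and not at C6 or C8 of the ambident phenoxide.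

8 ⇒ 3 + 4 (forward through 5, 6 and 7). C4–C4a and O1–C2 are cut, which opens ring C. This is the strategic cut: it reduces the bicycle to a commercial symmetric arene 4 and an acyclic ketoester 3 that already holds ring B, the 4'-methoxy group, C2, C3, C4 and the 3-oxygen. The demand is that the ester-derived carbon, not the ketone carbon, meets the ring carbon (chromone, not coumarin). The annulation must also stop after one ring, and the O3 acyl group must stay in place at about 240 °C.

3 ⇒ 2. The bond between the α-carbon and the ester oxygen of the pivaloyloxy group is cut, so the future O3 comes from a carboxylate nucleophile and the α-carbon becomes an electrophile. The gain is that the oxygenated ketoester is traced to a simple halide. The demand is substitution by a weakly basic carboxylate that outruns enolization of the doubly activated C–H.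

2 ⇒ 1. The Cα–Br bond is cut, which leads back to commercial 1. The demand is monobromination of the active methylene without a second bromination and without attack on the anisole ring.

## Other disconnections considered

Alternative 1: Ring C is cut at C3–C4 and O1–C2. Ring A comes as the salicylate acetonide A2, whose lactone carbonyl is C4 and whose ring oxygen is O1. Ring B with C2 and C3 comes as the α-(methoxymethoxy) ketone A3. In the forward key step the lithium enolate of A3 adds to the carbonyl of A2 and the tetrahedral intermediate collapses with loss of the acetonide carbon as a volatile ketone. The liberated C8a phenoxide then closes onto the aryl ketone when a weak acid is added, giving A1; removal of both acetal groups would complete 11.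
- In its favor: the chemistry runs between −78 °C and room temperature. C4 is already bonded to ring A, so neither C- versus O-acylation nor chromone versus coumarin arises. The prenyl ether is put on a simple arene early and is never heated.
- Against it here: the carbonyl of A2 is flanked by two ortho oxygens and is a hindered, deactivated electrophile. The diketone product is more acidic than A3 and consumes a second equivalent of enolate. Above all, the last step must strip two acetals with acid while the acid-labile prenyl ether is present, which invites ionization and chroman formation.
- Comparison: on thermal mildness and on avoiding a late chemoselective alkylation it is the better plan. On convergence (two fragments) it is equal. On structure it is weaker, because the symmetry of ring A is spent on stepwise protection to reach A2 (about three operations) rather than used. Its end game collides with the prenyl group, and it would need roughly seven operations against five.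

Alternative 2: Ring A is cut at four bonds (C8–C8a, C7–C8, C5–C6, C4a–C5) and built on a pyranone derived from kojic acid A7. In the forward key step the diazoketone A5 undergoes Wolff rearrangement to a vinylketene, which adds the siloxyalkyne A6 in a [2+2] fashion (ketene carbonyl carbon to the β-carbon of the ynol ether). 4π-Opening of the cyclobutenone, 6π-closure of the dienylketene and tautomerization then give phenol A4 (Danheiser benzannulation).
- In its favor: the 5-OH and the 7-oxygen emerge already differentiated, one as a free chelated phenol and one as a silyl ether, so O7 can be unmasked and alkylated without relying on acidity differences. Regiochemistry is dictated by the polarity of the ynol ether, and the 3-oxygen is native to A7.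
- Against it here: ring A is the one part of 11 that can be bought as a symmetric six-carbon unit. Making it instead requires protection, C–H arylation or halogenation and coupling on the pyranone, oxidation to the acid and diazoketone formation to reach A5, plus separate preparation of the moisture-sensitive A6. The migration of an electron-poor pyranonyl group and the photostability of the 4-pyranone chromophore at 350 nm are open questions, and diazo intermediates are a hazard.
- Comparison: it is the better plan on differentiating the ring A oxygens and is mechanistically the most instructive. On step economy (about ten operations against five) and on safety it is clearly worse.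

Alternative 3: Ring C is cut at C3–C4 and O1–C8a, with fluorine standing in for the ring A oxygens. In the forward key step the enolate of A3 (LiN(SiMe3)2) is C-acylated by 2,4,6-trifluorobenzoyl chloride A9. The enol oxygen of the resulting diketone then displaces an ortho fluoride by addition–elimination (K2CO3, DMF) to give A8.
- In its favor: both operations are low-temperature, reliable reaction types, and A9 is commercial. Its two ortho fluorides are equivalent, so the closure needs no regiocontrol, and no free phenol is handled.
- Against it here: O5 and O7 still have to be introduced after the key step by two further substitutions on A8. C5–F (ortho) and C7–F (para) are both activated by the C4 carbonyl, so site selectivity for the prenyloxy nucleophile is not assured. The second displacement must occur on a ring already deactivated by the first alkoxy group. A strongly basic alkoxide can also attack C2 of the pyranone, and the final acetal removal again meets the prenyl ether under acid.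
- Comparison: it is equal to the chosen plan in using the symmetry of a 1,3,5-trisubstituted ring A building block, and better in avoiding a 240 °C melt. It is worse in atom and step economy (fluorine as a placeholder for oxygen that 4 already carries; about seven operations) and in the selectivity problem at C5 versus C7.

Key step: step 3

Assumption: commercial 4 is dried to its anhydrous form before use, because water of crystallization would hydrolyze the ketene intermediate. The stereocenters of 2, 3, 6 and 7 are racemic or mixed and disappear when ring C aromatizes.

## Route

Step 1
Reactants: 1 ethyl 3-(4-methoxyphenyl)-3-oxopropanoate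
Product: 2 ethyl 2-bromo-3-(4-methoxyphenyl)-3-oxopropanoate (racemic)
Conditions: NBS (1.0 equiv), p-TsOH·H2O (10 mol%), CH2Cl2, 0 °C → rt
Reagents that add atoms: N-bromosuccinimide, O=C1CCC(=O)N1Br
Why: Acid-catalyzed electrophilic α-bromination of the active methylene through its enol; one equivalent of NBS should stop at the monobromide because 2 enolizes less readily than 1, and the anisole ring, deactivated by its para acyl group, is not attacked without a Lewis acid. The new stereocenter is racemic and is destroyed later.

Step 2
Reactants: 2 ethyl 2-bromo-3-(4-methoxyphenyl)-3-oxopropanoate (racemic)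
Product: 3 ethyl 3-(4-methoxyphenyl)-3-oxo-2-(pivaloyloxy)propanoate (racemic)
Conditions: CsO2CCMe3 (1.2 equiv), DMF, 0 °C → rt
Reagents that add atoms: cesium pivalate (CsO2CCMe3), [Cs+].[O-]C(=O)C(C)(C)C
Why: SN2 displacement of an α-halo carbonyl bromide by a carboxylate in a dipolar aprotic solvent, a substitution accelerated by the two flanking carbonyl groups; the weakly basic, well-dissociated cesium carboxylate favors substitution over enolization. The stereocenter stays racemic and is of no consequence.

Step 3
Reactants: 3 ethyl 3-(4-methoxyphenyl)-3-oxo-2-(pivaloyloxy)propanoate (racemic), 4 phloroglucinol (anhydrous, 1.5 equiv)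
Product: 8 5,7-dihydroxy-2-(4-methoxyphenyl)-4-oxo-4H-chromen-3-yl pivalate, via acylketene 5 (not isolated), via triketone 6 (not isolated), via hemiketal 7 (not isolated)
Conditions: neat melt, 240 °C, Ar sweep (−EtOH, −H2O)
Reagents that add atoms: none
Why: This is a Mentzer thermal condensation of a phenol with a β-ketoester, in its α-acyloxy variant that delivers a 3-oxygenated chromone. In the melt the enol of 3 loses ethanol to give acylketene 5, whose ketene carbon is attacked by a ring carbon of 4 (strongly carbon-nucleophilic through its keto tautomers) to form C4–C4a in triketone 6. A hydroxyl ortho to the new acyl group then adds to the 4-methoxybenzoyl carbonyl in a 6-exo-trig closure to hemiketal 7, and loss of water across C2–C3 completes O1–C2 within the aromatic γ-pyranone of 8. No stereocenter remains in 8; the centers of 3, 6 and 7 are racemic or mixed and are erased by the dehydration. The selectivity required is chromone over coumarin, and it rests on the neutral medium: without a protic or Lewis acid the ketone is not activated for Pechmann-type attack by the arene, so the ring carbon meets the ester-derived carbon and the phenol oxygen meets the ketone. Positional selectivity is not needed because the three C–H carbons and the three hydroxyls of 4 are equivalent, and a second annulation is disfavored once the first acyl group has deactivated ring A and 4 is kept in excess. The pivalate is chosen because its hindered carbonyl resists acyl transfer to the free phenols at 240 °C and it has no α-hydrogen from which a second ketene could form. The closest known reaction type is the solvent-free thermal phenol–β-ketoester chromone synthesis itself, run under a gas sweep that removes ethanol and water.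

Step 4
Reactants: 8 5,7-dihydroxy-2-(4-methoxyphenyl)-4-oxo-4H-chromen-3-yl pivalate, 9 prenyl bromide (1-bromo-3-methylbut-2-ene, 1.1 equiv)
Product: 10 5-hydroxy-2-(4-methoxyphenyl)-7-[(3-methylbut-2-en-1-yl)oxy]-4-oxo-4H-chromen-3-yl pivalate
Conditions: K2CO3 (1.2 equiv), acetone, reflux
Reagents that add atoms: none
Why: Williamson ether synthesis on the most acidic phenol: the 7-OH is para to the C4 carbonyl (a vinylogous acid), the 5-OH is held in a hydrogen bond to that carbonyl and the 3-oxygen is acylated, so about one equivalent of base and halide should alkylate O7 only. K2CO3 in acetone favors O- over C-alkylation of the phenoxide, and the temperature is far below that of an aromatic Claisen rearrangement.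

Step 5
Reactants: 10 5-hydroxy-2-(4-methoxyphenyl)-7-[(3-methylbut-2-en-1-yl)oxy]-4-oxo-4H-chromen-3-yl pivalate
Product: 11 3,5-dihydroxy-2-(4-methoxyphenyl)-7-[(3-methylbut-2-en-1-yl)oxy]-4H-chromen-4-one
Conditions: NaOMe (3 equiv), MeOH–THF, 0 °C → rt, Ar; then AcOH
Reagents that add atoms: none
Why: Base-mediated transesterification (Zemplén-type methanolysis): the 3-oxygen of a flavonol is a good leaving group, an enolate conjugated to the C4 carbonyl, so even the hindered pivalate should be cleaved near room temperature. The prenyl ether, the methyl ether and the pyranone are inert to cold methoxide, and argon protects the flavonol anion from oxidative ring cleavage until the acetic acid quench.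

## Compound list

1 | ethyl 3-(4-methoxyphenyl)-3-oxopropanoate | CCOC(=O)CC(=O)c1ccc(OC)cc1 | starting material
2 | ethyl 2-bromo-3-(4-methoxyphenyl)-3-oxopropanoate (racemic) | CCOC(=O)C(Br)C(=O)c1ccc(OC)cc1 | intermediate
3 | ethyl 3-(4-methoxyphenyl)-3-oxo-2-(pivaloyloxy)propanoate (racemic) | CCOC(=O)C(OC(=O)C(C)(C)C)C(=O)c1ccc(OC)cc1 | intermediate
4 | phloroglucinol (benzene-1,3,5-triol) | Oc1cc(O)cc(O)c1 | starting material
5 | 3-(4-methoxyphenyl)-1,3-dioxoprop-1-en-2-yl pivalate, the (4-methoxybenzoyl)(pivaloyloxy)ketene, not isolated | O=C=C(OC(=O)C(C)(C)C)C(=O)c1ccc(OC)cc1 | intermediate
6 | 1-(4-methoxyphenyl)-1,3-dioxo-3-(2,4,6-trihydroxyphenyl)propan-2-yl pivalate (racemic), not isolated | COc1ccc(cc1)C(=O)C(OC(=O)C(C)(C)C)C(=O)c1c(O)cc(O)cc1O | intermediate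
7 | 2,5,7-trihydroxy-2-(4-methoxyphenyl)-4-oxo-3,4-dihydro-2H-chromen-3-yl pivalate (racemic mixture of diastereomers), not isolated | COc1ccc(cc1)C1(O)Oc2cc(O)cc(O)c2C(=O)C1OC(=O)C(C)(C)C | intermediate
8 | 5,7-dihydroxy-2-(4-methoxyphenyl)-4-oxo-4H-chromen-3-yl pivalate | COc1ccc(-c2oc3cc(O)cc(O)c3c(=O)c2OC(=O)C(C)(C)C)cc1 | intermediate
9 | prenyl bromide (1-bromo-3-methylbut-2-ene) | CC(C)=CCBr | starting material
10 | 5-hydroxy-2-(4-methoxyphenyl)-7-[(3-methylbut-2-en-1-yl)oxy]-4-oxo-4H-chromen-3-yl pivalate | COc1ccc(-c2oc3cc(OCC=C(C)C)cc(O)c3c(=O)c2OC(=O)C(C)(C)C)cc1 | intermediate
11 | 3,5-dihydroxy-2-(4-methoxyphenyl)-7-[(3-methylbut-2-en-1-yl)oxy]-4H-chromen-4-one (CNP0163238.0) | COc1ccc(-c2oc3cc(OCC=C(C)C)cc(O)c3c(=O)c2O)cc1 | target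

## Step count and least certain steps

Total step count: 5. Longest linear sequence: 5 steps (1 → 2 → 3 → 8 → 10 → 11); 4 and 9 enter as bought.

Step 3 (key step). The most likely failure is diversion of the ketene before the C–C bond forms. Ketene 5 may be captured at a phenol oxygen without the later acyl shift to carbon, and the pivaloyl group may wander to a ring A hydroxyl. Product 8 may be annulated a second time during the long stay at 240 °C, and 4 may sublime out of the melt.
The fallback builds ring C through C2–C3 and O1–C2 on a preformed aryl ketone instead. It sets out from 4.
- Hoesch acylation of 4 with cyanomethyl benzoate (ZnCl2, HCl, Et2O, 0 °C; then hot water to hydrolyze the ketiminium salt) should give 2-oxo-2-(2,4,6-trihydroxyphenyl)ethyl benzoate F1.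
- Allan–Robinson condensation of F1 with 4-methoxybenzoic anhydride and NaO2CC6H4-4-OMe at about 180 °C, followed by brief KOH/aqueous ethanol hydrolysis of all aroyl esters under nitrogen, should give kaempferide, 3,5,7-trihydroxy-2-(4-methoxyphenyl)-4H-chromen-4-one F2.
- The 7-OH of F2, the most acidic, would then be etherified with 9 (K2CO3, 1.0 equiv, acetone), which brings the route back at 11.

Step 4. The risk is loss of site control in the alkylation. The phloroglucinol-type phenoxide is ambident and can be prenylated at C6 or C8, and any excess base can bring the chelated O5 into play.
The fallback sets out from 8 and returns at 10. It is a Mitsunobu etherification with 3-methylbut-2-en-1-ol, PPh3 and diisopropyl azodicarboxylate in THF at 0 °C. This engages only the most acidic phenol through an oxyphosphonium-activated alcohol, under neutral conditions. It makes no new compound.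

Step 5. The risk is slow acyl cleavage at the hindered carbonyl, so that the flavonol anion stays in base long enough for oxidative opening of ring C or for methoxide addition at C2.
The fallback carries the 3-oxygen as a more labile benzoate. It sets out from 2 and returns at 11.
- Displacement of the bromide of 2 with NaO2CPh in DMF should give ethyl 2-(benzoyloxy)-3-(4-methoxyphenyl)-3-oxopropanoate (racemic) F3.
- The same thermal condensation with 4 should give 5,7-dihydroxy-2-(4-methoxyphenyl)-4-oxo-4H-chromen-3-yl benzoate F4.
- Etherification with 9 and K2CO3 should give 5-hydroxy-2-(4-methoxyphenyl)-7-[(3-methylbut-2-en-1-yl)oxy]-4-oxo-4H-chromen-3-yl benzoate F5.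
- K2CO3 in methanol at 0 °C should then release 11.
The price is a less robust ester in the melt.

Step 2. The risk is proton transfer instead of substitution. The carboxylate may deprotonate the doubly activated C–H of 2, and the enolate may then abstract bromine from a second molecule or condense with it.
The fallback sets out from 1 and returns at 3.
- Regitz diazo transfer (4-acetamidobenzenesulfonyl azide, Et3N, MeCN) should give ethyl 2-diazo-3-(4-methoxyphenyl)-3-oxopropanoate F6.
- Rh2(OAc)4-catalyzed carbenoid O–H insertion into pivalic acid (CH2Cl2, rt) should give 3 without any α-halide.

## Further compounds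

F1 | step 3 | 2-oxo-2-(2,4,6-trihydroxyphenyl)ethyl benzoate | O=C(COC(=O)c1ccccc1)c1c(O)cc(O)cc1O
F2 | step 3 | kaempferide, 3,5,7-trihydroxy-2-(4-methoxyphenyl)-4H-chromen-4-one | COc1ccc(-c2oc3cc(O)cc(O)c3c(=O)c2O)cc1
F0 | step 4 | none | none
F3 | step 5 | ethyl 2-(benzoyloxy)-3-(4-methoxyphenyl)-3-oxopropanoate (racemic) | CCOC(=O)C(OC(=O)c1ccccc1)C(=O)c1ccc(OC)cc1
F4 | step 5 | 5,7-dihydroxy-2-(4-methoxyphenyl)-4-oxo-4H-chromen-3-yl benzoate | COc1ccc(-c2oc3cc(O)cc(O)c3c(=O)c2OC(=O)c4ccccc4)cc1
F5 | step 5 | 5-hydroxy-2-(4-methoxyphenyl)-7-[(3-methylbut-2-en-1-yl)oxy]-4-oxo-4H-chromen-3-yl benzoate | COc1ccc(-c2oc3cc(OCC=C(C)C)cc(O)c3c(=O)c2OC(=O)c4ccccc4)cc1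
F6 | step 2 | ethyl 2-diazo-3-(4-methoxyphenyl)-3-oxopropanoate | CCOC(=O)C(=[N+]=[N-])C(=O)c1ccc(OC)cc1
A1 | alternative 1 | 3,5-bis(methoxymethoxy)-2-(4-methoxyphenyl)-7-[(3-methylbut-2-en-1-yl)oxy]-4H-chromen-4-one | COCOc1c(-c2ccc(OC)cc2)oc2cc(OCC=C(C)C)cc(OCOC)c2c1=O
A2 | alternative 1 | 5-(methoxymethoxy)-2,2-dimethyl-7-[(3-methylbut-2-en-1-yl)oxy]-4H-1,3-benzodioxin-4-one | COCOc1cc(OCC=C(C)C)cc2OC(C)(C)OC(=O)c12
A3 | alternative 1 | 2-(methoxymethoxy)-1-(4-methoxyphenyl)ethan-1-one | COCOCC(=O)c1ccc(OC)cc1
A4 | alternative 2 | 5-hydroxy-3-(methoxymethoxy)-2-(4-methoxyphenyl)-7-(triisopropylsilyloxy)-4H-chromen-4-one | COCOc1c(-c2ccc(OC)cc2)oc2cc(O[Si](C(C)C)(C(C)C)C(C)C)cc(O)c2c1=O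
A5 | alternative 2 | 2-diazo-1-[5-(methoxymethoxy)-6-(4-methoxyphenyl)-4-oxo-4H-pyran-2-yl]ethan-1-one | [N-]=[N+]=CC(=O)c1cc(=O)c(OCOC)c(-c2ccc(OC)cc2)o1
A6 | alternative 2 | (ethynyloxy)triisopropylsilane | C#CO[Si](C(C)C)(C(C)C)C(C)C
A7 | alternative 2 | kojic acid, 5-hydroxy-2-(hydroxymethyl)-4H-pyran-4-one | OCc1cc(=O)c(O)co1
A8 | alternative 3 | 5,7-difluoro-3-(methoxymethoxy)-2-(4-methoxyphenyl)-4H-chromen-4-one | COCOc1c(-c2ccc(OC)cc2)oc2cc(F)cc(F)c2c1=O
A9 | alternative 3 | 2,4,6-trifluorobenzoyl chloride | O=C(Cl)c1c(F)cc(F)cc1F
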